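**Plan**

1. Retrosynthesis first cuts the two isovalerate C–O ester bonds (chain end on ring A, then the CH2O on ring B). It next cuts the terminal C–O bond of the butynyl chain back to a vinyl group, then the vinyl–alkyne C(sp2)–C(sp) bond, and last the C5'–C(sp) bond on ring A.
2. Forward, the chain is grown on a purchased bithiophene: ethynylation of ring A, one-pot aldehyde reduction and desilylation, vinylation to the but-3-en-1-ynyl group, esterification of the ring B carbinol, anti-Markovnikov hydration of the vinyl group, second esterification.
3. The enabling feature is the O–CH2–CH2–C≡C unit on C5' of ring A (the thiophene bearing the alkyne). Its oxygen sits on the sp3 carbon farthest from the ring, so the chain is a but-3-en-1-ynyl group hydrated at the terminal vinyl carbon.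
4. No ring is formed, since both thiophenes and the 2,2' bond are bought. The target has no stereocentre and no alkene geometry, so no stereocontrol is needed.

Key step: step 5

**Route**

Step 1
Reactants: 1 5'-bromo-2,2'-bithiophene-5-carbaldehyde; 2 ethynyltrimethylsilane
Product: 3 5'-[(trimethylsilyl)ethynyl]-2,2'-bithiophene-5-carbaldehyde
Conditions: 2 (1.5 equiv), PdCl2(PPh3)2 (3 mol %), CuI (6 mol %), Et3N/THF, 50 °C, degassed
Reagents that add atoms: none
Why: Sonogashira coupling, in which the ring A C–Br bond (activated through the bithiophene by the formyl group) adds oxidatively to zerovalent palladium formed in situ, the acetylide generated from 2 by CuI and Et3N transmetallates, and reductive elimination makes the C5'–C(sp) bond while the silyl cap blocks a second coupling and the aldehyde stays inert.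

Step 2
Reactants: 3 5'-[(trimethylsilyl)ethynyl]-2,2'-bithiophene-5-carbaldehyde
Product: 5 (5'-ethynyl-2,2'-bithiophen-5-yl)methanol, via silylalkynyl carbinol 4 (not isolated)
Conditions: NaBH4, MeOH/THF, 0 °C; then K2CO3 (0.3 equiv), rt; neutral aqueous work-up
Reagents that add atoms: none
Why: Hydride reduction of the aldehyde by NaBH4 is followed in the same flask by K2CO3-catalysed methanolysis of the C(sp)–Si bond (protodesilylation), two standard operations that the bithiophene tolerates, and the neutral work-up protects the acid-sensitive thenylic alcohol.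

Step 3
Reactants: 5 (5'-ethynyl-2,2'-bithiophen-5-yl)methanol; 6 vinyl bromide
Product: 7 [5'-(but-3-en-1-yn-1-yl)-2,2'-bithiophen-5-yl]methanol
Conditions: 6 (1 M in THF, 3 equiv), Pd(PPh3)4 (4 mol %), CuI (8 mol %), iPr2NH, THF, 0 °C → rt, sealed, degassed, dark
Reagents that add atoms: none
Why: Sonogashira coupling of a terminal alkyne with an alkenyl bromide, where vinyl bromide adds readily to zerovalent palladium below room temperature and couples with the acetylide from 5 to give the conjugated 1-en-3-yne, the free alcohol being a spectator and the exclusion of oxygen holding back Glaser dimerisation.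

Step 4
Reactants: 7 [5'-(but-3-en-1-yn-1-yl)-2,2'-bithiophen-5-yl]methanol; 8 3-methylbutanoyl chloride
Product: 9 [5'-(but-3-en-1-yn-1-yl)-2,2'-bithiophen-5-yl]methyl 3-methylbutanoate
Conditions: 8 (1.2 equiv), pyridine (2 equiv), DMAP (5 mol %), CH2Cl2, 0 °C
Reagents that add atoms: none
Why: DMAP-catalysed nucleophilic acyl substitution of the primary alcohol on the acid chloride, with pyridine trapping HCl so that neither the ionisable thenylic C–O bond nor the enyne is exposed to acid.

Step 5
Reactants: 9 [5'-(but-3-en-1-yn-1-yl)-2,2'-bithiophen-5-yl]methyl 3-methylbutanoate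
Product: 11 [5'-(4-hydroxybut-1-yn-1-yl)-2,2'-bithiophen-5-yl]methyl 3-methylbutanoate, via alkyl-9-BBN borane 10 (not isolated)
Conditions: 9-borabicyclo[3.3.1]nonane (0.5 M in THF, 1.1 equiv), THF, 0 °C → rt, dark; then NaBO3·4H2O (5 equiv), H2O, rt
Reagents that add atoms: sodium perborate tetrahydrate, [Na+].[O-]OB=O.O.O.O.O (the hydroxyl oxygen of 11); 9-borabicyclo[3.3.1]nonane, B1C2CCCC1CCC2 (boron and its bicyclic carbons, present only in intermediate 10)
Why: The monomeric dialkylborane adds its B–H bond across the vinyl C=C in a concerted syn four-centre transition state with boron on the terminal CH2, giving 10, and perborate then adds to boron and triggers a 1,2-shift of the alkyl group from boron to oxygen, so the bond made is the terminal C–O bond of 11. The closest known reaction type is the 9-borabicyclo[3.3.1]nonane hydroboration–oxidation of a terminal alkene beside an internal alkyne, including conjugated 1-en-3-ynes that give 3-alkyn-1-ols. No ring is closed and no stereocentre is created. The step needs chemoselectivity for the vinyl group over the triple bond and regioselectivity for the terminal carbon, and both are secured because the monosubstituted alkene is the least hindered π bond for the bulky bicyclic borane while the alkyne is disubstituted and flanked by ring A, helped by only a slight excess of reagent, low temperature and quenching once 9 is consumed. The thenylic ester should survive because this borane reduces esters only sluggishly and perborate oxidises at mildly basic pH and room temperature, conditions that also leave the thiophene sulfurs and the alkyne alone.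

Step 6
Reactants: 11 [5'-(4-hydroxybut-1-yn-1-yl)-2,2'-bithiophen-5-yl]methyl 3-methylbutanoate; 8 3-methylbutanoyl chloride
Product: 12 [5'-(4-[(3-methylbutanoyl)oxy]but-1-yn-1-yl)-2,2'-bithiophen-5-yl]methyl 3-methylbutanoate (target)
Conditions: 8 (1.3 equiv), pyridine (2 equiv), DMAP (5 mol %), CH2Cl2, 0 °C → rt
Reagents that add atoms: none
Why: The same DMAP-catalysed acylation, now of the unhindered primary homopropargylic alcohol, which is the only nucleophile left, so the existing ester and the alkyne are untouched and the target results.

**Compound list**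

1 | 5'-bromo-2,2'-bithiophene-5-carbaldehyde | O=Cc1ccc(-c2ccc(Br)s2)s1 | starting material
2 | ethynyltrimethylsilane | C#C[Si](C)(C)C | starting material
3 | 5'-[(trimethylsilyl)ethynyl]-2,2'-bithiophene-5-carbaldehyde | O=Cc1ccc(-c2ccc(C#C[Si](C)(C)C)s2)s1 | intermediate
4 | {5'-[(trimethylsilyl)ethynyl]-2,2'-bithiophen-5-yl}methanol | OCc1ccc(-c2ccc(C#C[Si](C)(C)C)s2)s1 | intermediate
5 | (5'-ethynyl-2,2'-bithiophen-5-yl)methanol | OCc1ccc(-c2ccc(C#C)s2)s1 | intermediate
6 | vinyl bromide (bromoethene) | C=CBr | starting material
7 | [5'-(but-3-en-1-yn-1-yl)-2,2'-bithiophen-5-yl]methanol | C=CC#Cc1ccc(-c2ccc(CO)s2)s1 | intermediate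
8 | 3-methylbutanoyl chloride | CC(C)CC(=O)Cl | starting material
9 | [5'-(but-3-en-1-yn-1-yl)-2,2'-bithiophen-5-yl]methyl 3-methylbutanoate | C=CC#Cc1ccc(-c2ccc(COC(=O)CC(C)C)s2)s1 | intermediate
10 | {5'-[4-(9-borabicyclo[3.3.1]nonan-9-yl)but-1-yn-1-yl]-2,2'-bithiophen-5-yl}methyl 3-methylbutanoate | CC(C)CC(=O)OCc1ccc(-c2ccc(C#CCCB3C4CCCC3CCC4)s2)s1 | intermediate
11 | [5'-(4-hydroxybut-1-yn-1-yl)-2,2'-bithiophen-5-yl]methyl 3-methylbutanoate | OCCC#Cc1ccc(-c2ccc(COC(=O)CC(C)C)s2)s1 | intermediate
12 | [5'-(4-[(3-methylbutanoyl)oxy]but-1-yn-1-yl)-2,2'-bithiophen-5-yl]methyl 3-methylbutanoate | CC(C)CC(=O)OCCC#Cc1ccc(-c2ccc(COC(=O)CC(C)C)s2)s1 | target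

**Totals**

Total step count: 6. Longest linear sequence: 6 steps (1 → 12).

**Steps most likely to fail**

Step 5. The borane may also add across the thienyl-conjugated triple bond, or add a second time, and so erode the chemoselectivity; some of the thenylic ester may also be lost during the oxidation. The fallback drops the hydration and brings the oxygen in with the chain. It sets out from 1: Sonogashira coupling with but-3-yn-1-ol (PdCl2(PPh3)2, CuI, Et3N, THF, 50 °C) should give 5'-(4-hydroxybut-1-yn-1-yl)-2,2'-bithiophene-5-carbaldehyde F1. Reduction with NaBH4 in MeOH at 0 °C should give the diol [5'-(4-hydroxybut-1-yn-1-yl)-2,2'-bithiophen-5-yl]methanol F2. Double acylation with 8 (2.5 equiv), pyridine and DMAP in CH2Cl2 then returns to the route at 12.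

Step 3. The terminal alkyne may dimerise oxidatively before it couples, the volatile bromide may escape from the flask, and the enyne may oligomerise in light. The fallback reverses the polarity of the coupling. It sets out from 5: bromination of the alkyne C–H bond with N-bromosuccinimide and catalytic AgNO3 in acetone in the dark should give [5'-(bromoethynyl)-2,2'-bithiophen-5-yl]methanol F3. A Stille coupling of F3 with tributyl(vinyl)stannane (Pd(PPh3)4, THF, rt) then returns to the route at 7.

Step 2. The free ethynylbithiophene may oligomerise on concentration, and the thenylic alcohol may ionise if the work-up turns acidic. The fallback never isolates a terminal alkyne and installs the ester before the vinyl group. It sets out from 3: reduction with NaBH4 in THF with a little MeOH at 0 °C, without carbonate, should allow 4 to be isolated. Acylation of 4 with 8, pyridine and DMAP should give {5'-[(trimethylsilyl)ethynyl]-2,2'-bithiophen-5-yl}methyl 3-methylbutanoate F4. A fluoride-triggered desilylative Sonogashira coupling of F4 with 6 (Pd(PPh3)4, CuI, CsF, DMF, rt) then returns to the route at 9.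

**Further compounds**

F1 | step 5 | 5'-(4-hydroxybut-1-yn-1-yl)-2,2'-bithiophene-5-carbaldehyde | O=Cc1ccc(-c2ccc(C#CCCO)s2)s1
F2 | step 5 | [5'-(4-hydroxybut-1-yn-1-yl)-2,2'-bithiophen-5-yl]methanol | OCCC#Cc1ccc(-c2ccc(CO)s2)s1
F3 | step 3 | [5'-(bromoethynyl)-2,2'-bithiophen-5-yl]methanol | OCc1ccc(-c2ccc(C#CBr)s2)s1
F4 | step 2 | {5'-[(trimethylsilyl)ethynyl]-2,2'-bithiophen-5-yl}methyl 3-methylbutanoate | CC(C)CC(=O)OCc1ccc(-c2ccc(C#C[Si](C)(C)C)s2)s1
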